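Chain locants C1'–C16' run from the benzene ring (ring A).

- **Cuts:** the side chain is cut at two bonds at once, C4'–C5' (allylic CH2 to the carbinol carbon) and C1'–aryl (benzylic CH2 to the ring A carbon next to the C1 oxygen); both phenols are masked as methyl ethers.
- **Enabling feature:** C1'–C2'=C3'(CH3)–C4' is an isoprene unit held between the ring A carbon and carbinol C5'. It is a homoallylic alcohol HO–C5'–C4'–C3'=C2' with the aryl group on the far allylic carbon C1', the pattern of a 1,4-addition of aryl and C(OH)R across isoprene. The target is therefore arene + isoprene + (2E,6E)-farnesal.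
- **Forward order:** farnesol is oxidised to farnesal; the aryl bromide is made in two steps from 4-methoxy-2-methylphenol; one nickel-catalysed operation joins the aryl group (as diarylzinc), isoprene and farnesal; oxidative demethylation and quinone reduction free the hydroquinone.
- **Stereochemistry:** C5' (S) from ligand control in the oxidative cyclisation of the key step; 2'E from aryl delivery to a syn-allylnickel; 6'E and 10'E carried unchanged from (2E,6E)-farnesol.

Key step: step 4

Assumption: the sense of induction of the chiral ligand in step 4 cannot be predicted safely, so the step is written for the ligand antipode that attacks the Si face of the aldehyde (5S); both antipodes are available.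

Step 1
Reactants: 1 (2E,6E)-farnesol
Product: 2 (2E,6E)-farnesal
Conditions: activated MnO2 (15 equiv), CH2Cl2, rt
Reagents that add atoms: none
Why: Allylic alcohol oxidation with MnO2 should stop at the enal and leave the 2E double bond and the remote alkenes untouched.

Step 2
Reactants: 3 4-methoxy-2-methylphenol
Product: 4 2-bromo-4-methoxy-6-methylphenol
Conditions: NBS (1.0 equiv), i-Pr2NH (10 mol %), CH2Cl2, 0 °C
Reagents that add atoms: N-bromosuccinimide (O=C1CCC(=O)N1Br)
Why: Electrophilic aromatic bromination in which the free hydroxyl is the strongest director and C6 is its only open ortho/para position, with amine-mediated bromine delivery through a hydrogen bond to the OH reinforcing ortho attack.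

Step 3
Reactants: 4 2-bromo-4-methoxy-6-methylphenol
Product: 5 1-bromo-2,5-dimethoxy-3-methylbenzene
Conditions: MeI, K2CO3, acetone, reflux
Reagents that add atoms: iodomethane (CI)
Why: Williamson ether synthesis on the phenoxide, which should be clean despite the two ortho substituents because the electrophile is the smallest possible.

Step 4
Reactants: 5 1-bromo-2,5-dimethoxy-3-methylbenzene, 6 isoprene, 2 (2E,6E)-farnesal
Product: 9 (2E,5S,6E,10E)-1-(2,5-dimethoxy-3-methylphenyl)-3,7,11,15-tetramethylhexadeca-2,6,10,14-tetraen-5-ol, via aryllithium 7 (not isolated), via diarylzinc 8 (not isolated)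
Conditions: t-BuLi (2.0 equiv), THF, −78 °C; ZnCl2 (0.5 equiv), −78 °C to rt; solution of 8 (1.2 equiv) added over 2 h to 2 (1.0 equiv), 6 (4 equiv), Ni(cod)2 (zerovalent nickel, 10 mol %), spirobiindane-7,7'-diol-derived N,N-dimethylphosphoramidite (one antipode, 12 mol %), THF, 0 °C to rt; H2O work-up
Reagents that add atoms: none
Why: Proposed new method: zerovalent nickel bearing one chiral phosphoramidite binds isoprene and the zinc-activated C=O of 2 and couples them oxidatively, C1 of isoprene (the CH2 next to the methyl-bearing carbon, C4' of the target) to the aldehyde carbon (C5'), giving an oxanickelacycle that is at once a nickel alkoxide and an η3-allyl; the alkoxide oxygen then takes zinc from 8, one aryl group passes to nickel and reductive elimination joins it to the unsubstituted allyl terminus (C1'). The closest known reaction types are the racemic Ni(acac)2-catalysed three-component coupling of diarylzinc, isoprene and aldehydes to (E)-5-aryl-3-methylpent-3-en-1-ols and the enantioselective nickel/monodentate-phosphoramidite couplings of aldehydes with dienes or alkynes and dialkylzinc, which run through the same oxidative cyclisation; new is their union, that is ligand-controlled enantioselection in the arylative coupling of a simple diene, here with an enal. The product gains no ring (the five-membered nickelacycle is transient). The only new stereocentre, C5', is fixed in the oxidative cyclisation, in which the ligand antipode is chosen so that the Si face of the aldehyde is attacked and the 5S alcohol results. The step needs 1,4- and not 1,2-addition across the diene with the aldehyde at C1 and the aryl at C4 of isoprene, E geometry at C2'=C3', 1,2-reaction of the enal and a catalytic cycle faster than direct aryl transfer from zinc to the aldehyde. These should be secured by the higher electron density at the methyl-substituted diene terminus, by aryl delivery to the less hindered end of a syn-η3-allyl, by the β,β-disubstitution of 2 and by slow addition of 8 to an excess of isoprene.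

Step 5
Reactants: 9 (2E,5S,6E,10E)-1-(2,5-dimethoxy-3-methylphenyl)-3,7,11,15-tetramethylhexadeca-2,6,10,14-tetraen-5-ol
Product: 11 2-[(2E,5S,6E,10E)-5-hydroxy-3,7,11,15-tetramethylhexadeca-2,6,10,14-tetraen-1-yl]-6-methylbenzene-1,4-diol (CNP0314458.1), via quinone 10 (not isolated)
Conditions: (NH4)2Ce(NO3)6 (2.5 equiv), MeCN/H2O 2:1, 0 °C, 15 min; extraction into Et2O, then aq. Na2S2O4, rt, under argon
Reagents that add atoms: water (O)
Why: Oxidative demethylation of a hydroquinone dimethyl ether, in which the 1,4-dimethoxyarene is oxidised far more easily than the trisubstituted alkenes and water replaces both methoxy groups to give the para-quinone, followed by dithionite reduction to the hydroquinone; short contact at 0 °C should spare the allylic C5' alcohol and its configuration.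

Compound list
1 | (2E,6E)-farnesol, (2E,6E)-3,7,11-trimethyldodeca-2,6,10-trien-1-ol | CC(C)=CCC/C(C)=C/CC/C(C)=C/CO | starting material
2 | (2E,6E)-farnesal, (2E,6E)-3,7,11-trimethyldodeca-2,6,10-trienal | CC(C)=CCC/C(C)=C/CC/C(C)=C/C=O | intermediate
3 | 4-methoxy-2-methylphenol | COc1ccc(O)c(C)c1 | starting material
4 | 2-bromo-4-methoxy-6-methylphenol | COc1cc(C)c(O)c(Br)c1 | intermediate
5 | 1-bromo-2,5-dimethoxy-3-methylbenzene | COc1cc(C)c(OC)c(Br)c1 | intermediate
6 | isoprene, 2-methylbuta-1,3-diene | C=CC(C)=C | starting material
7 | (2,5-dimethoxy-3-methylphenyl)lithium | [Li]c1cc(OC)cc(C)c1OC | intermediate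
8 | bis(2,5-dimethoxy-3-methylphenyl)zinc | COc1cc(C)c(OC)c(c1)[Zn]c1cc(OC)cc(C)c1OC | intermediate
9 | (2E,5S,6E,10E)-1-(2,5-dimethoxy-3-methylphenyl)-3,7,11,15-tetramethylhexadeca-2,6,10,14-tetraen-5-ol | CC(C)=CCC/C(C)=C/CC/C(C)=C/[C@@H](O)C/C(C)=C/Cc1cc(OC)cc(C)c1OC | intermediate
10 | 2-[(2E,5S,6E,10E)-5-hydroxy-3,7,11,15-tetramethylhexadeca-2,6,10,14-tetraen-1-yl]-6-methylcyclohexa-2,5-diene-1,4-dione | CC(C)=CCC/C(C)=C/CC/C(C)=C/[C@@H](O)C/C(C)=C/CC1=CC(=O)C=C(C)C1=O | intermediate
11 | 2-[(2E,5S,6E,10E)-5-hydroxy-3,7,11,15-tetramethylhexadeca-2,6,10,14-tetraen-1-yl]-6-methylbenzene-1,4-diol | CC(C)=CCC/C(C)=C/CC/C(C)=C/[C@@H](O)C/C(C)=C/Cc1cc(O)cc(C)c1O | target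

Total step count: 5. Longest linear sequence: 4 steps (steps 2, 3, 4, 5 from 4-methoxy-2-methylphenol); step 1 supplies the second branch.

Steps most likely to fail

Step 4 (Proposed new method). Facial discrimination in the oxidative cyclisation may be weak with a small, conformationally free diene and a hindered enal. Direct aryl transfer from zinc to the aldehyde may outrun the catalytic cycle, and E geometry may erode under a ligand-bearing catalyst. The fallback uses known chemistry only, sets out from 5, 6 and 2 and returns at 9. The diarylzinc 8 is made as in step 4 and the coupling is run without chiral ligand, with Ni(acac)2 (divalent nickel precatalyst, 10 mol %) in THF at rt. This known racemic arylative three-component coupling should give racemic (2E,6E,10E)-1-(2,5-dimethoxy-3-methylphenyl)-3,7,11,15-tetramethylhexadeca-2,6,10,14-tetraen-5-ol F1. Allylic oxidation with MnO2 in CH2Cl2 should give the dienone (2E,6E,10E)-1-(2,5-dimethoxy-3-methylphenyl)-3,7,11,15-tetramethylhexadeca-2,6,10,14-tetraen-5-one F2. Corey–Bakshi–Shibata reduction with the (R)-methyl oxazaborolidine (20 mol %) and catecholborane in toluene at −78 °C, the alkenyl group acting as the large substituent, should then deliver the 5S alcohol 9.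

Step 5. The acidic oxidant may ionise the allylic C5' alcohol (1,3-transposition, elimination), the side chain may be over-oxidised, and the hydroquinone may re-oxidise in air during work-up. The fallback replaces the methyl ethers by fluoride-labile silyl ethers, sets out from 4 and returns at 11.
- BBr3 in CH2Cl2 (−78 to 0 °C) should demethylate 4 to 2-bromo-6-methylbenzene-1,4-diol F3.
- TBSCl and imidazole in DMF should give 2-bromo-1,4-bis(tert-butyldimethylsilyloxy)-6-methylbenzene F4.
- Direct insertion of Mg in the presence of LiCl and ZnCl2 (0.5 equiv) in THF at rt avoids an aryllithium and its silyl migration, and should give bis[2,5-bis(tert-butyldimethylsilyloxy)-3-methylphenyl]zinc F5.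
- Coupling of F5 with 6 and 2 under the nickel conditions of step 4 should give (2E,5S,6E,10E)-1-[2,5-bis(tert-butyldimethylsilyloxy)-3-methylphenyl]-3,7,11,15-tetramethylhexadeca-2,6,10,14-tetraen-5-ol F6.
- TBAF buffered with AcOH in THF at 0 °C under argon should free 11 without acid or oxidant.

Step 2. Bromination may occur at the position ortho to the methoxy group and para to the methyl group, a second bromine may enter, or the 4-methoxyphenol may be oxidised to the quinone. The fallback fixes the position by directed ortho-metalation, sets out from 3 and returns at 4.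
- Et2NCOCl and NaH in THF should give 4-methoxy-2-methylphenyl N,N-diethylcarbamate F7.
- s-BuLi/TMEDA in THF at −78 °C should lithiate the only free position ortho to the carbamate, giving 2-lithio-4-methoxy-6-methylphenyl N,N-diethylcarbamate F8.
- Quenching with 1,2-dibromoethane should give 2-bromo-4-methoxy-6-methylphenyl N,N-diethylcarbamate F9.
- NaOH in EtOH/H2O at reflux should hydrolyse the carbamate to 4.

Further compounds
F1 | step 4 | racemic (2E,6E,10E)-1-(2,5-dimethoxy-3-methylphenyl)-3,7,11,15-tetramethylhexadeca-2,6,10,14-tetraen-5-ol | CC(C)=CCC/C(C)=C/CC/C(C)=C/C(O)C/C(C)=C/Cc1cc(OC)cc(C)c1OC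
F2 | step 4 | (2E,6E,10E)-1-(2,5-dimethoxy-3-methylphenyl)-3,7,11,15-tetramethylhexadeca-2,6,10,14-tetraen-5-one | CC(C)=CCC/C(C)=C/CC/C(C)=C/C(=O)C/C(C)=C/Cc1cc(OC)cc(C)c1OC
F3 | step 5 | 2-bromo-6-methylbenzene-1,4-diol | Cc1cc(O)cc(Br)c1O
F4 | step 5 | 2-bromo-1,4-bis(tert-butyldimethylsilyloxy)-6-methylbenzene | Cc1cc(O[Si](C)(C)C(C)(C)C)cc(Br)c1O[Si](C)(C)C(C)(C)C
F5 | step 5 | bis[2,5-bis(tert-butyldimethylsilyloxy)-3-methylphenyl]zinc | Cc1cc(O[Si](C)(C)C(C)(C)C)cc([Zn]c2cc(O[Si](C)(C)C(C)(C)C)cc(C)c2O[Si](C)(C)C(C)(C)C)c1O[Si](C)(C)C(C)(C)C
F6 | step 5 | (2E,5S,6E,10E)-1-[2,5-bis(tert-butyldimethylsilyloxy)-3-methylphenyl]-3,7,11,15-tetramethylhexadeca-2,6,10,14-tetraen-5-ol | CC(C)=CCC/C(C)=C/CC/C(C)=C/[C@@H](O)C/C(C)=C/Cc1cc(O[Si](C)(C)C(C)(C)C)cc(C)c1O[Si](C)(C)C(C)(C)C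
F7 | step 2 | 4-methoxy-2-methylphenyl N,N-diethylcarbamate | CCN(CC)C(=O)Oc1ccc(OC)cc1C
F8 | step 2 | 2-lithio-4-methoxy-6-methylphenyl N,N-diethylcarbamate | CCN(CC)C(=O)Oc1c([Li])cc(OC)cc1C
F9 | step 2 | 2-bromo-4-methoxy-6-methylphenyl N,N-diethylcarbamate | CCN(CC)C(=O)Oc1c(Br)cc(OC)cc1C
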